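The comparison I began from set two clocks in this flask against each other: the exchange of the conformers and the work of the catalyst.

substrate 0.050 M; other conformer 0.0500 M; precatalyst 25 µM; time 8.0 min

    substrate ⇌ other conformer (K1 = 4.9, k1 = 4.1 s⁻¹)
    substrate + catalyst → catalyst + target (k2 = 7000 M⁻¹ s⁻¹)
    catalyst + other conformer → catalyst + isomer of the product (k3 = 8400 M⁻¹ s⁻¹)
    precatalyst → catalyst (k4 = 0.18 s⁻¹)
    substrate + target → side product (k5 = 3.9 M⁻¹ s⁻¹)

- why nothing more happens at 8.0 min, or that something still does (other conformer counts as not reacted) (no working catalyst is left / forward and back rates have come level / it is still moving / all of the substrate has reacted)
- how much of the substrate and other conformer together has reacted by 8.0 min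
- how much target there is at 8.0 min, in percent of the substrate and other conformer together charged
- how much isomer of the product there is at 8.0 min, in percent of the substrate and other conformer together charged
- how much side product there is at 8.0 min, in percent of the substrate and other conformer together charged

- percent here means substrate units held: one side product counts as two
- in a conversion other conformer counts as not yet reacted
- the reaction counts as stopped when no species that holds the substrate and other conformer together changes by six tenths of a point or more over the second half of the time
- run time (flask): 8.0 min

On the fastest rung I put the exchange, whose relaxation rate is the forward constant plus the back constant, the latter being the forward constant divided by the equilibrium constant, other conformer over substrate: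

τx = 1 / (4.1 s⁻¹ + 4.1 s⁻¹ / 4.9) = 0.203 s

The next rung was the birth of catalyst from precatalyst, and beside it the time constant τc of the conformer pool under the full catalyst charge:

τa = 1 / 0.18 s⁻¹ = 5.56 s

τc = (1 + 4.9) / (25 µM × (7000 M⁻¹ s⁻¹ + 8400 M⁻¹ s⁻¹ × 4.9)) = 4.90 s

Since τx was much shorter than τa and τc, I treated the exchange as balanced, so the equal charges lost their say before catalyst had done much. The lowest rung was the loss of target to the substrate of that balanced pool, taken at its starting size:

τs = (1 + 4.9) / (3.9 M⁻¹ s⁻¹ × (0.050 M + 0.0500 M)) = 15.1 s

This was slower than τc, so I expected some side product but not most of the material. The run time was far longer than τc, so I committed to full conversion.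

With the pool balanced, the catalyst cancels from the ratio of the two catalytic rates, which leaves the selectivity factor ρ, target made per isomer of the product made:

ρ = 7000 M⁻¹ s⁻¹ / (8400 M⁻¹ s⁻¹ × 4.9) = 0.170

My reckoning stopped there, with 14.5 % of the catalyst's output as target and no figure for side product.

The forecast said all of the substrate has reacted, with conversion 100 %, target 11.7 %, isomer of the product 83.2 % and side product 5.1 %, holding that “they stay equilibrated at about 17% substrate and 83% other conformer”.

In the flask the midpoint of conversion came at 0.124 min, while catalyst and both conformers were present and the catalytic steps and the side step ran together. By 8.00 min the outcome in this flask was that all of the substrate has reacted, at 100 % conversion, with target 11.7 %, isomer of the product 83.3 % and side product 5.03 %. Each side product holds one target unit, so target made over isomer read 0.171 against ρ. In this flask the target answer moved by 5 points with precatalyst down at 4.75 µM. The neighbour with 0.20 M of other conformer gave target 8.84 %, isomer of the product 81.3 % and side product 9.85 %, and the same count there read 0.169.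

The constants used here are assumed; the result is computed.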